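## Structural features

The target is a labdane-type bicycle: a trans-fused decalin (ring A = C1–C5 and C10, ring B = C5–C10) with a 5-acetoxy-3-methylpentyl chain (C11–C15, methyl C16) on C9. Ring A carries the 3β-methoxy group (3S) next to the gem-dimethyl quaternary carbon C4, which adjoins the ring-fusion methine C5 (5R, H α) and the methyl-bearing quaternary C10 (10S). C3, C4, C5 and C10 therefore form one unbroken congested array. Ring B holds a tetrasubstituted C8=C9 alkene, flanked by the quaternary C10 on one side and by the allylic 7β-acetoxy stereocentre (7S) on the other. C13 (S) lies in the chain, too far from the ring stereocentres for any relay. The fragile points are the allylic C7 acetate (ionisation, elimination to a diene, ester cleavage), the primary C15 acetate, and the tetrasubstituted alkene, which tolerates neither strong acid nor ozone. The real difficulty is threefold: the two quaternary carbons around C5 with an equatorial oxygen at C3, the hindered alkene with two different carbon substituents, and the independent configuration at C13. The key step exploits the fact that C4 is a gem-dimethyl carbon between the oxygenated C3 and C5: a C5 isopropenyl group becomes, after gain of one hydrogen atom, the tertiary C4 radical with both methyl groups in place, and its addition to a C3 aldehyde forms C3–C4, the C3 oxygen and ring A together.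

## Logic of the disconnections

**28 ⇐ 27 ⇐ 26 ⇐ 25 ⇐ 24.** The acetyl C–O bond at C7 is cut first, then the C7–H bond by way of the ketone. The ring-building chemistry needs the C7 oxygen on the α face, where it steers C5 and C10, whereas 28 needs it β. Passing through 26 turns this mismatch into a hydride addition with a known facial preference. The gain is that C7 travels as a robust silyl ether from the start. The demand is clean axial hydride delivery to 26 and survival of the C15 acetate.

**24 ⇐ 18 + 23.** The C9–C11 bond is cut, which separates all ring stereocentres (18) from C13 (23). Each half is then made from its own chiral-pool source, and the alkene position is fixed by the electrophile. The demand is an sp2–sp3 coupling at a fully substituted alkene carbon next to a quaternary centre.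

**23 ⇐ 22 ⇐ 21 ⇐ 20 ⇐ 19.** The C–Zn bond goes back to a C–I bond, this to a C–CO2H bond with loss of one carbon, and the acid to the trisubstituted alkene of 19. The C1 oxygen of 19 is kept as the future C15 acetate, which fixes the sense at C13. The gain is a C13 stereocentre bought rather than made. The demand is an oxidative cleavage and a decarboxylative iodination that leave the acetate and the stereocentre alone.

**18 ⇐ 16 ⇐ 14 ⇐ 13.** The C9–O sulfonyl bond, the C8–CH3 bond and the O–CH3 bond at C3 are cut in turn. The C9 ketone of 13 is enolisable only toward C8, so both enolate steps are regiochemically unambiguous. The demand is that the C7 silyloxy group, β to the enolate carbon, is not expelled.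

**13 ⇐ 12.** The C3–C4 bond is cut, which opens ring A and removes the C3 stereocentre and one quaternary-carbon problem at once. The forward step must generate a tertiary radical at C4 selectively, close a six-membered ring onto an aldehyde faster than the radical is reduced, and place the new oxygen equatorial.

**12 ⇐ 11 ⇐ 9.** The aldehyde is taken back to the primary alcohol and this to the terminal alkene of an allyl group. The gain is that the three-carbon arm enters as the most reliable enolate electrophile. The demand is hydroboration of a monosubstituted alkene in the presence of a 1,1-disubstituted one and a ketone.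

**9 ⇐ 5 + 6 + 7.** The C4–C5 and C10–C1 bonds are cut, as a conjugate addition and an enolate alkylation in one flask. Both ring-fusion stereocentres are thereby derived from the single stereocentre of 5. The forward step must add 6 trans to the silyloxy group and 7 trans to the new isopropenyl group.

**5 ⇐ 4 ⇐ 3 ⇐ 1.** The C7–O bond is traced back to the C–C bond that holds the isopropenyl group of 1. The gain is an enantiopure enone from a cheap terpene. The demand is an oxidative C–C to C–O exchange with retention.

## Other disconnections considered

**Alternative 1:** Both rings are cut at once, at C5–C10 and C7–C8, which opens the decalin to the acyclic keto enoate A2. This is an ethyl ketone with the C10 methine, tethered through C1–C3 and the gem-dimethyl C4 to an (E)-enoate. In the forward sense KOt-Bu in t-BuOH would equilibrate the ketone enolates. The C10 enolate would add 6-exo to the enoate β-carbon C5, and the C8 enolate would then acylate at the C7 ester. Deprotonation of the 1,3-dione A1 would pull the equilibria forward.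

- In its favour: two rings and two C–C bonds form in one flask, C8 is already methylated, and C7 arrives at the ketone level, so no silyl ether and no inversion at C7 are needed. A vinylogous ester of A1, 1,2-addition at C9 and transposition would reach an enone of the type of 26 in two or three operations. On step economy after the key step this is better than the chosen plan, which needs steps 8–10 and 14–16 to go from 13 to 26.
- Against it: the Michael bond joins a fully substituted enolate carbon to a β-carbon that carries the quaternary C4, so three contiguous congested carbons must form in a reversible, sterically sensitive step. The only stereocentre in A2 is C3, which would have to control both C10 and C5 across the gem-dimethyl group. The thermodynamic preference for a trans over a cis 10-methyl decalindione is small, and a wrong ring fusion could be corrected only by retro-Michael opening. A2 needs its own enantioselective construction of a neopentyl methyl ether. The transposition also needs a hard organometallic side chain, which excludes the acetate that the chosen route carries.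
- Comparison: this is a two-electron cascade under thermodynamic control against a kinetically controlled radical closure. It builds more of ring B per step, but the ring fusion is less secure than in the chosen plan, where C5 and C10 come from substrate-controlled additions to a ring. Total length is expected to be similar once A2 is made.

**Alternative 2:** Ring B is cut at C7–C8 and C9–C10. This gives the ring A diene A4, a 2-vinylcyclohexene whose ring alkene is the tetrasubstituted C5=C10, and the ynoate A5. Heating would give the 1,4-cyclohexadiene A3 by [4+2] cycloaddition. The ester carbon (future C11) would end on C9 and the alkyne methyl on C8, as the polarisation of both partners predicts.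

- In its favour: the tetrasubstituted C8=C9 alkene with its methyl group and a one-carbon handle on C9 arises directly. No hindered ketone has to become an enol triflate and no sp2–sp3 coupling next to C10 is needed; on this point the alternative is better than the chosen plan. C7 is doubly allylic in A3 and so is activated for later oxidation.
- Against it: C10 becomes quaternary by bond formation at a tetrasubstituted diene terminus, with C4 pressing on the vinyl group in the s-cis conformer. A β-methyl ynoate is a weak dienophile, so forcing conditions are likely. The diene faces are distinguished only by the remote C3 methoxy group. C5 is sp2 in A3, so the trans fusion must come later from a site- and face-selective reduction beside the enoate. C7 must still be oxidised. The ester must be extended by a four-carbon unit bearing C13, which means an sp3–sp3 coupling at a hindered allylic carbon.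
- Comparison: this is a concerted thermal cycloaddition with weak stereocontrol against a radical closure whose ring fusion is already fixed. It is shorter to the bicyclic core and longer from the core to 28. The two plans are equal in needing a chiral-pool source for C13.

**Alternative 3:** Ring B is cut at C8–C9 and C5–C10 into the enal A7 and the 2-silyloxy diene A8. A7 holds C9, C10, the C10 methyl, the C1 aldehyde carbon and the whole side chain. A8 holds C5–C8 with the C8 methyl, plus C4, C3 and a vinyl group. A chiral oxazaborolidinium triflimide would activate A7 for an exo-selective [4+2] cycloaddition to the adduct A6. Ring A would then be closed by methylenation of the aldehyde, ring-closing metathesis with a second-generation Grubbs catalyst and hydrogenation. The silyl enol ether is the latent C7 ketone.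

- In its favour: it is the most convergent plan, with catalyst control at C5 and C10, C7 at the ketone level, and the C8 methyl and the full side chain present from the start. A7 is 19 with its carbon skeleton intact after silylation and allylic oxidation. This is better than the chosen plan, which discards four of the ten carbons of 19. Exo selectivity is the normal preference of α-methyl enals, and that is what the trans relation of C1 and C4 needs.
- Against it: a β-alkyl α-methyl enal is among the least reactive dienophiles even when activated. The diene terminus C5 carries the quaternary C4, so the C5–C10 bond joins two congested carbons. The acid-labile silyl dienol ether must survive a strong Lewis acid. The resident C3 stereocentre creates matched and mismatched pairings with the catalyst. After the cycloaddition three steps are still needed for ring A, and the C8=C9 alkene must be introduced by a regioselective dehydrogenation toward C8–C9 rather than C5–C6.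
- Comparison: this is a catalyst-controlled concerted cycloaddition against a substrate-controlled radical closure. It is the equal of the chosen plan in total length, better in convergence and carbon economy, and weaker in the likelihood that the central bond forms at all.

Key step: step 7

**Remarks on the chemistry**

- Bicyclic compounds are named on the target (labdane) numbering; β is the face of the C10 methyl group.
- Cleaving the alkene of 19 alone would leave one methylene too many between the metal-bearing carbon and C13. The fragment is therefore shortened by one carbon through iododecarboxylation (step 13). Keeping the C1 oxygen of (S)-19 as C15 gives 13S.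
- At C3 the equatorial preference of the carbonyl oxygen is ascribed to the axial hydrogens on C1 and C5. An axial oxygen at C3 would point to the α face and would not meet the β-axial C10 methyl.
- Disiamylborane is used in step 5 because it strongly prefers monosubstituted over 1,1-disubstituted alkenes. The O-methylation in step 8 is done under non-basic conditions because 13 holds an enolisable β-silyloxy ketone. The C15 acetate of the target is carried from step 11.
- Assumption: C8 of 16 is left as an epimer mixture, since it becomes sp2 in step 10.

## Route

Step 1
Reactants: 1 (R)-carvone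
Product: 3 (R)-5-acetoxy-2-methylcyclohex-2-en-1-one, via methoxy hydroperoxide 2 (not isolated)
Conditions: O3, CH2Cl2/MeOH, −78 °C; then Ac2O, Et3N, DMAP (cat.), −78 °C → rt
Reagents that add atoms: ozone, [O-][O+]=O; methanol, CO
Why: Ozone attacks the electron-rich 1,1-disubstituted alkene rather than the conjugated one and methanol traps the carbonyl oxide as 2; acetylation of the hydroperoxide triggers a Criegee rearrangement in which the ring carbon migrates to oxygen with retention. The acetyl group of 3 is the former isopropenyl C–CH3 unit, so the stereocentre of 1 becomes the oxygen-bearing carbon unchanged.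

Step 2
Reactants: 3 (R)-5-acetoxy-2-methylcyclohex-2-en-1-one
Product: 4 (R)-5-hydroxy-2-methylcyclohex-2-en-1-one
Conditions: K2CO3 (cat.), MeOH, 0 °C, short reaction time
Reagents that add atoms: none
Why: Base-catalysed transesterification removes the acetate; low temperature and brief exposure keep the β-hydroxy enone from eliminating toward the cresol.

Step 3
Reactants: 4 (R)-5-hydroxy-2-methylcyclohex-2-en-1-one
Product: 5 (R)-5-[(tert-butyldimethylsilyl)oxy]-2-methylcyclohex-2-en-1-one
Conditions: TBSCl, imidazole, DMF, rt
Reagents that add atoms: tert-butyldimethylsilyl chloride, CC(C)(C)[Si](C)(C)Cl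
Why: Standard silylation of a secondary alcohol under nearly neutral conditions; the bulky silyl ether is the directing group for the next step.

Step 4
Reactants: 5 (R)-5-[(tert-butyldimethylsilyl)oxy]-2-methylcyclohex-2-en-1-one; 6 isopropenylmagnesium bromide; 7 allyl bromide
Product: 9 (2S,3S,5R)-5-[(tert-butyldimethylsilyl)oxy]-2-methyl-2-(prop-2-en-1-yl)-3-(prop-1-en-2-yl)cyclohexan-1-one, via bromomagnesium enolate 8 (not isolated)
Conditions: 6 (1.5 equiv), CuBr·SMe2 (20 mol %), THF, −78 → −40 °C; then 7 (4 equiv), HMPA, −40 → 0 °C
Reagents that add atoms: none
Why: Copper-catalysed conjugate addition followed by alkylation of the regiodefined enolate (three-component coupling). The isopropenyl group should enter trans to the silyloxy group, setting C5, and allyl bromide should approach the enolate face opposite the new isopropenyl group, setting the quaternary C10 with methyl cis and allyl trans to it.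

Step 5
Reactants: 9 (2S,3S,5R)-5-[(tert-butyldimethylsilyl)oxy]-2-methyl-2-(prop-2-en-1-yl)-3-(prop-1-en-2-yl)cyclohexan-1-one
Product: 11 (2S,3S,5R)-5-[(tert-butyldimethylsilyl)oxy]-2-(3-hydroxypropyl)-2-methyl-3-(prop-1-en-2-yl)cyclohexan-1-one, via alkylborane 10 (not isolated)
Conditions: Sia2BH (1.5 equiv, from BH3·THF and 2-methylbut-2-ene), THF, 0 °C; then NaBO3·4H2O, THF/H2O, rt
Reagents that add atoms: sodium perborate, [Na+].[O-]B1OO1
Why: Anti-Markovnikov hydroboration–oxidation; the hindered dialkylborane should take the monosubstituted alkene much faster than the 1,1-disubstituted isopropenyl group beside the quaternary carbon, or the hindered ketone. Perborate oxidises the borane without the strong base that could expel the β-silyloxy group.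

Step 6
Reactants: 11 (2S,3S,5R)-5-[(tert-butyldimethylsilyl)oxy]-2-(3-hydroxypropyl)-2-methyl-3-(prop-1-en-2-yl)cyclohexan-1-one
Product: 12 3-[(1S,2S,4R)-4-[(tert-butyldimethylsilyl)oxy]-1-methyl-6-oxo-2-(prop-1-en-2-yl)cyclohexyl]propanal
Conditions: DMP, NaHCO3, CH2Cl2, 0 °C → rt; used at once
Reagents that add atoms: none
Why: Buffered Dess–Martin oxidation of the primary alcohol (also of any hemiketal form, through the open chain) gives the keto aldehyde without acid or base that could trigger an intramolecular aldol between C8 and C3.

Step 7
Reactants: 12 3-[(1S,2S,4R)-4-[(tert-butyldimethylsilyl)oxy]-1-methyl-6-oxo-2-(prop-1-en-2-yl)cyclohexyl]propanal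
Product: 13 7α-(tert-butyldimethylsilyloxy)-3β-hydroxy-4,4,10β-trimethyl-5α-decalin-9-one
Conditions: Fe(acac)3 (30 mol %), PhSiH3 (2.5 equiv), EtOH (degassed), 60 °C
Reagents that add atoms: none
Why: Fe(acac)3 and PhSiH3 in ethanol generate an iron hydride that transfers a hydrogen atom to the CH2 terminus of the isopropenyl group, the only electron-rich unhindered alkene terminus in 12, which creates the tertiary C4 radical and completes the gem-dimethyl group. The radical adds to the aldehyde carbon C3 in a 6-exo-trig closure through a chair in which the C5–C4 and C10–C1 bonds are both equatorial on ring B, so ring A forms trans-fused with no change at C5 or C10. The alkoxy radical is reduced by divalent iron to the iron alkoxide and protonated by ethanol, which removes it before β-scission can reopen the ring and returns trivalent iron to the cycle. The closest known reaction type is the iron-hydride hydrogen-atom-transfer cyclization of alkenes onto ketones under the same reagents; an aldehyde acceptor is less often used but is the more electrophilic and less hindered carbonyl. The one new stereocentre, C3, is set by the chair: the carbonyl oxygen takes the equatorial (β) position because an axial oxygen would point to the α face and meet the axial hydrogens on C1 and C5, and coordination to iron enlarges it further, which gives the 3β-alcohol. The step needs hydrogen-atom transfer to the 1,1-disubstituted alkene rather than reduction of either carbonyl, and addition to the aldehyde rather than the C9 ketone; the first is inherent in the reagent and the second is secured because attack at C9 would close a four-membered ring. Premature reduction of the radical is limited by the high effective molarity of the aldehyde, which the trans substituents on C5 and C10 already hold gauche to the radical centre.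

Step 8
Reactants: 13 7α-(tert-butyldimethylsilyloxy)-3β-hydroxy-4,4,10β-trimethyl-5α-decalin-9-one
Product: 14 7α-(tert-butyldimethylsilyloxy)-3β-methoxy-4,4,10β-trimethyl-5α-decalin-9-one
Conditions: Me3OBF4, 1,8-bis(dimethylamino)naphthalene, 4 Å MS, CH2Cl2, rt
Reagents that add atoms: trimethyloxonium tetrafluoroborate, C[O+](C)C.F[B-](F)(F)F
Why: O-Methylation of a hindered neopentyl alcohol by an oxonium salt with a non-nucleophilic proton scavenger; no enolate is formed, so the ketone and the β-silyloxy group are untouched and C3 keeps its configuration.

Step 9
Reactants: 14 7α-(tert-butyldimethylsilyloxy)-3β-methoxy-4,4,10β-trimethyl-5α-decalin-9-one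
Product: 16 7α-(tert-butyldimethylsilyloxy)-3β-methoxy-4,4,8,10β-tetramethyl-5α-decalin-9-one (C8 epimers), via lithium enolate 15 (not isolated)
Conditions: LDA (1.1 equiv), THF, −78 °C; then MeI (5 equiv), −78 → −40 °C
Reagents that add atoms: iodomethane, CI
Why: Kinetic enolate alkylation; C10 is quaternary, so deprotonation can occur only at C8. At −78 °C the lithium enolate should be methylated faster than it expels the silyloxy group; the C8 configuration is irrelevant.

Step 10
Reactants: 16 7α-(tert-butyldimethylsilyloxy)-3β-methoxy-4,4,8,10β-tetramethyl-5α-decalin-9-one (C8 epimers)
Product: 18 7α-(tert-butyldimethylsilyloxy)-3β-methoxy-4,4,8,10β-tetramethyl-5α-octal-8-en-9-yl trifluoromethanesulfonate, via potassium enolate 17 (not isolated)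
Conditions: KHMDS (1.3 equiv), THF, −78 °C; then PhNTf2, −78 → −20 °C
Reagents that add atoms: N-phenylbis(trifluoromethanesulfonimide), O=S(=O)(N(c1ccccc1)S(=O)(=O)C(F)(F)F)C(F)(F)F
Why: O-Sulfonylation of the only possible enolate gives the tetrasubstituted enol triflate, as is routine for 2,2,6-trisubstituted cyclohexanones. Both C8 epimers converge and the C8=C9 alkene is placed without ambiguity.

Step 11
Reactants: 19 (S)-citronellol
Product: 20 (S)-citronellyl acetate
Conditions: Ac2O, pyridine, DMAP (cat.), CH2Cl2, rt
Reagents that add atoms: acetic anhydride, CC(=O)OC(C)=O
Why: Acetylation of the primary alcohol installs the C15 acetate of the target at the outset, where it also serves as the protecting group.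

Step 12
Reactants: 20 (S)-citronellyl acetate
Product: 21 (4S)-6-acetoxy-4-methylhexanoic acid
Conditions: RuCl3·xH2O (2 mol %), NaIO4 (4 equiv), MeCN/EtOAc/H2O, rt
Reagents that add atoms: sodium periodate, [Na+].[O-]I(=O)(=O)=O; water, O
Why: Catalytic RuO4 cleaves the trisubstituted alkene to the carboxylic acid and acetone; the ester and the stereocentre, which bears no activated hydrogen, are not affected.

Step 13
Reactants: 21 (4S)-6-acetoxy-4-methylhexanoic acid
Product: 22 (3R)-5-iodo-3-methylpentyl acetate
Conditions: PhI(OAc)2, I2, cyclohexane, hν (tungsten lamp), reflux
Reagents that add atoms: iodine, II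
Why: Hunsdiecker-type iododecarboxylation through an acyl hypoiodite: light-induced homolysis, loss of CO2 and iodine capture of the primary radical remove the surplus carbon and install the handle for zinc insertion. The stereocentre is two bonds from the radical and is unchanged; its descriptor changes only because iodine alters the priorities.

Step 14
Reactants: 18 7α-(tert-butyldimethylsilyloxy)-3β-methoxy-4,4,8,10β-tetramethyl-5α-octal-8-en-9-yl trifluoromethanesulfonate; 22 (3R)-5-iodo-3-methylpentyl acetate
Product: 24 (13S)-7α-(tert-butyldimethylsilyloxy)-3β-methoxylabd-8-en-15-yl acetate, via alkylzinc iodide 23 (not isolated)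
Conditions: 22, Zn dust (activated with TMSCl and BrCH2CH2Br), DMA, 40 °C; then 18, Pd(dppf)Cl2 (10 mol %), THF/DMA, 60 °C
Reagents that add atoms: none
Why: Zinc inserts into the primary C–I bond with the ester tolerated, and Negishi coupling joins C11 to C9. The wide-bite-angle ferrocenyl diphosphine favours reductive elimination over β-hydride elimination from the alkylpalladium intermediate; no stereocentre is formed.

Step 15
Reactants: 24 (13S)-7α-(tert-butyldimethylsilyloxy)-3β-methoxylabd-8-en-15-yl acetate
Product: 25 (13S)-7α-hydroxy-3β-methoxylabd-8-en-15-yl acetate
Conditions: TBAF, AcOH (1:1), THF, rt → 45 °C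
Reagents that add atoms: none
Why: Fluoride cleaves the silyl ether; buffering with acetic acid protects the primary acetate from basic cleavage and avoids the acid that would ionise the allylic alcohol.

Step 16
Reactants: 25 (13S)-7α-hydroxy-3β-methoxylabd-8-en-15-yl acetate
Product: 26 (13S)-3β-methoxy-7-oxolabd-8-en-15-yl acetate
Conditions: DMP, NaHCO3, CH2Cl2, rt
Reagents that add atoms: none
Why: Oxidation of the only free hydroxyl gives the 8-en-7-one and erases the α configuration at C7. Dess–Martin periodinane is chosen because the quasi-axial allylic alcohol is a slow substrate for MnO2, which would be used instead only if the C15 hydroxyl were free.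

Step 17
Reactants: 26 (13S)-3β-methoxy-7-oxolabd-8-en-15-yl acetate
Product: 27 (13S)-7β-hydroxy-3β-methoxylabd-8-en-15-yl acetate
Conditions: NaBH4, CeCl3·7H2O, MeOH, −40 → 0 °C
Reagents that add atoms: none
Why: Luche 1,2-reduction of the enone; the small hydride should enter along the axial trajectory from the α face and give the quasi-equatorial 7β-alcohol, as is usual for 7-oxo-8-enes of this ring system. The acetate is inert at this temperature.

Step 18
Reactants: 27 (13S)-7β-hydroxy-3β-methoxylabd-8-en-15-yl acetate
Product: 28 (13S)-3β-methoxylabd-8-ene-7β,15-diyl diacetate
Conditions: Ac2O, pyridine, DMAP (cat.), CH2Cl2, 0 °C → rt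
Reagents that add atoms: acetic anhydride, CC(=O)OC(C)=O
Why: Nucleophile-catalysed acetylation of the allylic alcohol under basic, non-ionising conditions retains the C7 configuration and would restore the C15 acetate if any had been lost.

## Compound list

1 | (R)-carvone | CC1=CC[C@H](CC1=O)C(C)=C | starting material
2 | (5R)-5-(1-hydroperoxy-1-methoxyethyl)-2-methylcyclohex-2-en-1-one (epimers at the peroxy carbon) | CC1=CC[C@H](CC1=O)C(C)(OC)OO | intermediate (not isolated)
3 | (R)-5-acetoxy-2-methylcyclohex-2-en-1-one | CC1=CC[C@H](CC1=O)OC(C)=O | intermediate
4 | (R)-5-hydroxy-2-methylcyclohex-2-en-1-one | CC1=CC[C@H](CC1=O)O | intermediate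
5 | (R)-5-[(tert-butyldimethylsilyl)oxy]-2-methylcyclohex-2-en-1-one | CC1=CC[C@H](CC1=O)O[Si](C)(C)C(C)(C)C | intermediate
6 | isopropenylmagnesium bromide | CC(=C)[Mg]Br | starting material
7 | allyl bromide | C=CCBr | starting material
8 | bromomagnesium C9–C10 enolate from conjugate addition to 5 (isopropenyl on C5 β, silyloxy on C7 α) | CC1=C(O[Mg]Br)C[C@H](O[Si](C)(C)C(C)(C)C)C[C@H]1C(C)=C | intermediate (not isolated)
9 | (2S,3S,5R)-5-[(tert-butyldimethylsilyl)oxy]-2-methyl-2-(prop-2-en-1-yl)-3-(prop-1-en-2-yl)cyclohexan-1-one | C=CC[C@]1(C)C(=O)C[C@H](O[Si](C)(C)C(C)(C)C)C[C@H]1C(C)=C | intermediate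
10 | bis(3-methylbutan-2-yl)borane adduct at the terminal carbon of the allyl group of 9 | CC(C)C(C)B(C(C)C(C)C)CCC[C@]1(C)C(=O)C[C@H](O[Si](C)(C)C(C)(C)C)C[C@H]1C(C)=C | intermediate (not isolated)
11 | (2S,3S,5R)-5-[(tert-butyldimethylsilyl)oxy]-2-(3-hydroxypropyl)-2-methyl-3-(prop-1-en-2-yl)cyclohexan-1-one | OCCC[C@]1(C)C(=O)C[C@H](O[Si](C)(C)C(C)(C)C)C[C@H]1C(C)=C | intermediate
12 | 3-[(1S,2S,4R)-4-[(tert-butyldimethylsilyl)oxy]-1-methyl-6-oxo-2-(prop-1-en-2-yl)cyclohexyl]propanal | O=CCC[C@]1(C)C(=O)C[C@H](O[Si](C)(C)C(C)(C)C)C[C@H]1C(C)=C | intermediate (key-step precursor)
13 | 7α-(tert-butyldimethylsilyloxy)-3β-hydroxy-4,4,10β-trimethyl-5α-decalin-9-one | O[C@H]1CC[C@]2(C)C(=O)C[C@H](O[Si](C)(C)C(C)(C)C)C[C@H]2C1(C)C | intermediate (key-step product)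
14 | 7α-(tert-butyldimethylsilyloxy)-3β-methoxy-4,4,10β-trimethyl-5α-decalin-9-one | CO[C@H]1CC[C@]2(C)C(=O)C[C@H](O[Si](C)(C)C(C)(C)C)C[C@H]2C1(C)C | intermediate
15 | lithium C8–C9 enolate of 14 | CO[C@H]1CC[C@]2(C)C(O[Li])=C[C@H](O[Si](C)(C)C(C)(C)C)C[C@H]2C1(C)C | intermediate (not isolated)
16 | 7α-(tert-butyldimethylsilyloxy)-3β-methoxy-4,4,8,10β-tetramethyl-5α-decalin-9-one (C8 epimers) | CO[C@H]1CC[C@]2(C)C(=O)C(C)[C@H](O[Si](C)(C)C(C)(C)C)C[C@H]2C1(C)C | intermediate
17 | potassium C8–C9 enolate of 16 | CO[C@H]1CC[C@]2(C)C(O[K])=C(C)[C@H](O[Si](C)(C)C(C)(C)C)C[C@H]2C1(C)C | intermediate (not isolated)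
18 | 7α-(tert-butyldimethylsilyloxy)-3β-methoxy-4,4,8,10β-tetramethyl-5α-octal-8-en-9-yl trifluoromethanesulfonate | CO[C@H]1CC[C@]2(C)C(OS(=O)(=O)C(F)(F)F)=C(C)[C@H](O[Si](C)(C)C(C)(C)C)C[C@H]2C1(C)C | intermediate
19 | (S)-citronellol | CC(C)=CCC[C@H](C)CCO | starting material
20 | (S)-citronellyl acetate | CC(C)=CCC[C@H](C)CCOC(C)=O | intermediate
21 | (4S)-6-acetoxy-4-methylhexanoic acid | OC(=O)CC[C@H](C)CCOC(C)=O | intermediate
22 | (3R)-5-iodo-3-methylpentyl acetate | ICC[C@H](C)CCOC(C)=O | intermediate
23 | [(3R)-5-acetoxy-3-methylpentyl]zinc iodide | I[Zn]CC[C@H](C)CCOC(C)=O | intermediate (not isolated)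
24 | (13S)-7α-(tert-butyldimethylsilyloxy)-3β-methoxylabd-8-en-15-yl acetate | CO[C@H]1CC[C@]2(C)C(CC[C@H](C)CCOC(C)=O)=C(C)[C@H](O[Si](C)(C)C(C)(C)C)C[C@H]2C1(C)C | intermediate
25 | (13S)-7α-hydroxy-3β-methoxylabd-8-en-15-yl acetate | CO[C@H]1CC[C@]2(C)C(CC[C@H](C)CCOC(C)=O)=C(C)[C@H](O)C[C@H]2C1(C)C | intermediate
26 | (13S)-3β-methoxy-7-oxolabd-8-en-15-yl acetate | CO[C@H]1CC[C@]2(C)C(CC[C@H](C)CCOC(C)=O)=C(C)C(=O)C[C@H]2C1(C)C | intermediate
27 | (13S)-7β-hydroxy-3β-methoxylabd-8-en-15-yl acetate | CO[C@H]1CC[C@]2(C)C(CC[C@H](C)CCOC(C)=O)=C(C)[C@@H](O)C[C@H]2C1(C)C | intermediate
28 | (13S)-3β-methoxylabd-8-ene-7β,15-diyl diacetate | CO[C@H]1CC[C@]2(C)C(CC[C@H](C)CCOC(C)=O)=C(C)[C@@H](OC(C)=O)C[C@H]2C1(C)C | target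

## Step count and least certain steps

Total step count: 18. Longest linear sequence: 15 steps (steps 1–10 and 14–18, from 1 to 28); the side-chain branch (steps 11–13) joins at step 14.

**Step 7 (key step).** The tertiary radical may be quenched by a second hydrogen-atom transfer, which would simply hydrogenate the isopropenyl group. The alkoxy radical may also fragment back before it is reduced, because addition of a hindered tertiary radical to an aldehyde is reversible. Incomplete equatorial placement of the carbonyl oxygen would erode selectivity at C3.

Fallback, setting out from 11 and returning to the route at 13. Buffered mCPBA epoxidation of the isopropenyl group would give the epoxy alcohol F1, and Dess–Martin oxidation the epoxy aldehyde F2. Cp2TiCl (from Cp2TiCl2 and Zn dust, THF) opens the epoxide to the same tertiary C4 radical, now bearing a CH2O–Ti group. This radical adds to the aldehyde, and a second equivalent of trivalent titanium captures the alkoxy radical at once, which should give the diol F3. Selective acylation of the primary hydroxyl with O-phenyl chlorothionoformate gives the thionocarbonate F4. Barton–McCombie reduction (Bu3SnH, AIBN, toluene, reflux) turns the CH2O group into the second methyl group and delivers 13.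

**Step 4.** C-Allylation of the hindered, fully substituted magnesium enolate may be slow. Proton transfer between enolate and product could then lead to over-alkylation or to loss of the silyloxy group by β-elimination.

Fallback, setting out from 5 and returning at 9. The enolate from the same conjugate addition is trapped on oxygen with allyl chloroformate to give the allyl enol carbonate F5. Pd(PPh3)4 in THF then effects decarboxylative Tsuji allylation. The π-allyl fragment should again be delivered to the enolate face opposite the isopropenyl group, under neutral conditions.

**Step 5.** Hydroboration may spill over to the isopropenyl group, and the borane may reduce the C9 ketone. Ketone reduction is harmless, because step 6 would reoxidise it. Loss of the isopropenyl group would end the route.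

Fallback, setting out from 9 and returning at 12 (no new compound; F0). Aldehyde-selective Wacker oxidation (PdCl2(PhCN)2, CuCl2, AgNO2, O2, t-BuOH/MeNO2, rt) converts the monosubstituted alkene directly to the aldehyde. 1,1-Disubstituted alkenes are poor substrates for divalent palladium under these conditions, and steps 5 and 6 are bypassed.

**Step 9.** The C7 silyloxy group is axial and β to the enolate carbon, so it is well aligned for E1cB elimination from 15 on warming. The same hazard recurs for 17 in step 10. Proton exchange may also cause double methylation at C8.

Fallback, setting out from 14 and returning at 16. HF·pyridine in THF removes the silyl group to give the hydroxy ketone F6. LDA (2.2 equiv) forms the alkoxide–enolate dianion, from which an oxide cannot be expelled, and MeI alkylates at carbon to give the methylated hydroxy ketone F7. TBSOTf and 2,6-lutidine then restore the silyl ether.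

**Step 14.** Oxidative addition and transmetalation at the tetrasubstituted triflate beside the quaternary C10 may be slow. That would give time for β-hydride elimination, reduction of the triflate or homocoupling of the zinc reagent.

Fallback, setting out from 21 and 18 and returning at 24. Kochi oxidative decarboxylation of 21 (Pb(OAc)4, Cu(OAc)2 (cat.), pyridine, benzene, 80 °C) gives the terminal alkene F8. Hydroboration with 9-BBN gives the B-alkyl borane F9. This is coupled with 18 under B-alkyl Suzuki–Miyaura conditions (Pd(dppf)Cl2, AsPh3, Cs2CO3, DMF/THF/H2O), where base-assisted transmetalation from boron is less sensitive to the hindrance at C9.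

**Step 17.** Hydride delivery to the C7 carbonyl may show poor facial selectivity and return part of the material as the 7α-alcohol 25. Some conjugate reduction is also possible.

Fallback, setting out from 25 and returning at 28 (no new compound; F0). Mitsunobu reaction of the 7α-alcohol with acetic acid (PPh3, DIAD, toluene, 0 °C → rt) inverts C7 and installs the acetate in one operation, bypassing steps 16–18. It is the second choice because SN2′ attack and elimination compete at a hindered allylic centre.

## Further compounds

F1 | step 7 | epoxide of the isopropenyl group of 11 (epimers at the epoxide carbon) | OCCC[C@]1(C)C(=O)C[C@H](O[Si](C)(C)C(C)(C)C)C[C@H]1C2(C)CO2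
F2 | step 7 | epoxy keto aldehyde from oxidation of F1 | O=CCC[C@]1(C)C(=O)C[C@H](O[Si](C)(C)C(C)(C)C)C[C@H]1C2(C)CO2
F3 | step 7 | 7α-(tert-butyldimethylsilyloxy)-3β-hydroxy-4-(hydroxymethyl)-4,10β-dimethyl-5α-decalin-9-one (C4 configuration open) | O[C@H]1CC[C@]2(C)C(=O)C[C@H](O[Si](C)(C)C(C)(C)C)C[C@H]2C1(C)CO
F4 | step 7 | O-phenyl thionocarbonate of the primary hydroxyl of F3 | O[C@H]1CC[C@]2(C)C(=O)C[C@H](O[Si](C)(C)C(C)(C)C)C[C@H]2C1(C)COC(=S)Oc3ccccc3
F5 | step 4 | allyl enol carbonate of the conjugate-addition enolate | CC1=C(OC(=O)OCC=C)C[C@H](O[Si](C)(C)C(C)(C)C)C[C@H]1C(C)=C
F0 | step 5 | none | none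
F6 | step 9 | 7α-hydroxy-3β-methoxy-4,4,10β-trimethyl-5α-decalin-9-one | CO[C@H]1CC[C@]2(C)C(=O)C[C@H](O)C[C@H]2C1(C)C
F7 | step 9 | 7α-hydroxy-3β-methoxy-4,4,8,10β-tetramethyl-5α-decalin-9-one (C8 epimers) | CO[C@H]1CC[C@]2(C)C(=O)C(C)[C@H](O)C[C@H]2C1(C)C
F8 | step 14 | (3R)-3-methylpent-4-en-1-yl acetate | C=C[C@H](C)CCOC(C)=O
F9 | step 14 | 9-[(3S)-5-acetoxy-3-methylpentyl]-9-borabicyclo[3.3.1]nonane | B1(CC[C@H](C)CCOC(C)=O)C2CCCC1CCC2
F0 | step 17 | none | none
A1 | alternative 1 | 3β-methoxy-4,4,8,10β-tetramethyl-5α-decalin-7,9-dione (C8 enolisable) | CO[C@H]1CC[C@]2(C)C(=O)C(C)C(=O)C[C@H]2C1(C)C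
A2 | alternative 1 | methyl (2E,5S)-5-methoxy-4,4,8-trimethyl-9-oxoundec-2-enoate (C8 epimers) | CCC(=O)C(C)CC[C@H](OC)C(C)(C)/C=C/C(=O)OC
A3 | alternative 2 | bicyclic 5,8-diene with C8 methyl, C9 methyl ester, quaternary C10 and 3β-methoxy group | CO[C@H]1CC[C@]2(C)C(C(=O)OC)=C(C)CC=C2C1(C)C
A4 | alternative 2 | (4S)-2-ethenyl-4-methoxy-1,3,3-trimethylcyclohex-1-ene | CO[C@H]1CCC(C)=C(C=C)C1(C)C
A5 | alternative 2 | methyl but-2-ynoate | CC#CC(=O)OC
A6 | alternative 3 | ring B cyclohexene aldehyde with C7 silyl enol ether, quaternary C10 and the side chain on C9 | O=C[C@]1(C)[C@@H](CC[C@H](C)CCO[Si](C)(C)C(C)(C)C)[C@@H](C)C(O[Si](C)(C)C(C)(C)C)=C[C@H]1C(C)(C)[C@@H](OC)C=C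
A7 | alternative 3 | (2E,6S)-8-[(tert-butyldimethylsilyl)oxy]-2,6-dimethyloct-2-enal | O=C/C(C)=C/CC[C@H](C)CCO[Si](C)(C)C(C)(C)C
A8 | alternative 3 | tert-butyl{[(2Z,4E,7S)-7-methoxy-6,6-dimethylnona-2,4,8-trien-3-yl]oxy}dimethylsilane | C/C=C(O[Si](C)(C)C(C)(C)C)/C=C/C(C)(C)[C@@H](OC)C=C
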